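**Strategy.** Everything rests on making ring D (C8–C14–C13–C16–C15, ent-kaurane numbering) from the six-membered ring C8–C14–C13–C12–C16–C15 of a bicyclo[2.2.2]octanone. A radical at C13 adds to the C16 ketone and C16 moves from C12 to C13, so the contraction exploits the C16 carbonyl and the vicinal C15/C16 oxygenation of the target. That precursor, carrying C15 as a dimethyl ketal, arises in one operation from a guaiacol ester of the ring A alcohol by oxidative dearomatisation and intramolecular Diels–Alder reaction; the future C7 lactone is the tether and C8 and C9 are set there. Ring A comes from 4,4-dimethylcyclohexadienone by asymmetric conjugate addition and oxa-Michael closure; methyl addition to C16 completes the target.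

Key step: step 8

Remark on the chemistry: locants follow the ent-kaurane-type numbering of the target (ring A = C1–C5/C10 with the C1 ketone and the C3–O–C6 ether; C20 and C7 = lactone CH2 and carbonyl; ring C = C8, C9, C11–C14; ring D = C8, C14, C13, C16, C15); the target is (3S,5S,8S,9S,10S,13R,16R). Bpin = 4,4,5,5-tetramethyl-1,3,2-dioxaborolan-2-yl. Compounds 1 and 6 are taken as commercial. The CIP letter at C5 changes between 2 and 4 only because substituent priorities change; the spatial arrangement is the same throughout.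

Step 1
Reactants: 1 4,4-dimethylcyclohexa-2,5-dien-1-one
Product: 2 (5R,6S)-6-(1-hydroxyethyl)-4,4-dimethyl-5-(Bpin-methyl)cyclohex-2-en-1-one (both carbinol epimers)
Conditions: Zn(CH2Bpin)2 (pre-formed from ICH2Bpin and Et2Zn), Cu(OTf)2 (2 mol%), (S,R,R)-binaphthol bis(1-phenylethyl)phosphoramidite (4 mol%; antipode if the sense of induction requires it), toluene, −30 °C; then MeCHO, −30 to 0 °C; aq. NH4Cl
Reagents that add atoms: bis[(4,4,5,5-tetramethyl-1,3,2-dioxaborolan-2-yl)methyl]zinc, CC1(C)OB(C[Zn]CB2OC(C)(C)C(C)(C)O2)OC1(C)C; acetaldehyde, CC=O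
Why: Cu–phosphoramidite-catalysed enantioselective conjugate addition of a diorganozinc to the prochiral 4,4-dialkylcyclohexadienone (Feringa-type desymmetrisation) should set C5 under ligand control, and the zinc enolate is intercepted regiospecifically at C10 by acetaldehyde (tandem conjugate addition–aldol), the boronate serving as a masked C6 hydroxyl.

Step 2
Reactants: 2 (5R,6S)-6-(1-hydroxyethyl)-4,4-dimethyl-5-(Bpin-methyl)cyclohex-2-en-1-one
Product: 4 (5S,6E)-6-ethylidene-4,4-dimethyl-5-(Bpin-methyl)cyclohex-2-en-1-one, via mesylate 3 (not isolated)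
Conditions: MsCl, Et3N, CH2Cl2, 0 °C; then DBU, rt
Reagents that add atoms: none
Why: Mesylation and E1cB elimination complete an aldol condensation to the cross-conjugated ethylidene dienone; C5–H is not acidified by this enone, so its configuration should persist.

Step 3
Reactants: 4 (5S,6E)-6-ethylidene-4,4-dimethyl-5-(Bpin-methyl)cyclohex-2-en-1-one
Product: 5 (5S,6S)-6-ethenyl-6-(hydroxymethyl)-4,4-dimethyl-5-(Bpin-methyl)cyclohex-2-en-1-one
Conditions: LiN(iPr)2, THF, −78 °C; monomeric CH2O in THF, −78 °C; AcOH quench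
Reagents that add atoms: formaldehyde, C=O
Why: γ-Deprotonation gives the extended lithium dienolate, whose kinetic α-selective aldol addition to formaldehyde (deconjugative α-functionalisation) should create the C10 quaternary centre and the vinyl group, the electrophile entering anti to the pseudo-axial C5 borylmethyl group so that C20 is trans to C6.

Step 4
Reactants: 6 3-hydroxy-2-methoxybenzoic acid
Product: 8 3-[(tert-butyldimethylsilyl)oxy]-2-methoxybenzoyl chloride, via bis-silyl ester 7 (not isolated)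
Conditions: TBSCl, imidazole, DMF, rt; then (COCl)2, cat. DMF, CH2Cl2, 0 °C to rt
Reagents that add atoms: tert-butyldimethylsilyl chloride, C[Si](C)(Cl)C(C)(C)C; oxalyl chloride, O=C(Cl)C(Cl)=O
Why: Exhaustive silylation followed by direct exchange of the silyl ester with oxalyl chloride/DMF gives the acid chloride under neutral conditions with the phenol still protected.

Step 5
Reactants: 5 (5S,6S)-6-ethenyl-6-(hydroxymethyl)-4,4-dimethyl-5-(Bpin-methyl)cyclohex-2-en-1-one; 8 3-[(tert-butyldimethylsilyl)oxy]-2-methoxybenzoyl chloride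
Product: 9 [(1S,6S)-1-ethenyl-5,5-dimethyl-2-oxo-6-(Bpin-methyl)cyclohex-3-en-1-yl]methyl 3-[(tert-butyldimethylsilyl)oxy]-2-methoxybenzoate
Conditions: pyridine, DMAP (cat.), CH2Cl2, 0 °C to rt
Reagents that add atoms: none
Why: DMAP-catalysed acylation of the neopentyl primary alcohol installs the future lactone ester under weakly basic conditions that should not provoke retro-aldol loss of formaldehyde.

Step 6
Reactants: 9 [(1S,6S)-1-ethenyl-5,5-dimethyl-2-oxo-6-(Bpin-methyl)cyclohex-3-en-1-yl]methyl 3-[(tert-butyldimethylsilyl)oxy]-2-methoxybenzoate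
Product: 12 [(1S,2S,5S)-2-ethenyl-8,8-dimethyl-3-oxo-6-oxabicyclo[3.2.1]octan-2-yl]methyl 3-hydroxy-2-methoxybenzoate, via borate ester 10 (not isolated), via hydroxy enone 11 (not isolated)
Conditions: Me3NO, THF, 60 °C; then TBAF, THF, 0 °C to rt; aq. NH4Cl
Reagents that add atoms: trimethylamine N-oxide, C[N+](C)(C)[O-]
Why: Amine-oxide oxidation of the primary C–B bond unmasks the C6 oxygen, fluoride cleaves the borate and the aryl silyl ether, and the basic medium should drive a 5-exo-trig oxa-Michael addition of the C6 alkoxide to C3, which can only close cis across ring A so that C3 is dictated by C5.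

Step 7
Reactants: 12 [(1S,2S,5S)-2-ethenyl-8,8-dimethyl-3-oxo-6-oxabicyclo[3.2.1]octan-2-yl]methyl 3-hydroxy-2-methoxybenzoate
Product: 14 (3S,5S,8S,9S,10S,12R)-spiro-lactone bicyclo[2.2.2]oct-13-en-16-one 15,15-dimethyl ketal (Diels–Alder adduct), via masked o-benzoquinone 13 (not isolated)
Conditions: PhI(OAc)2, MeOH, 0 °C; then evaporation, toluene (0.005 M), 110 °C
Reagents that add atoms: methanol, CO
Why: Oxidative dearomatisation of the guaiacol to a masked o-benzoquinone is followed by an intramolecular inverse-demand Diels–Alder reaction with the vinyl group; the ester tether enforces C8–C9 and C12–C11 bonding, C10 should sit syn to the new C13=C14 bridge away from the C15 ketal, and the diene face should be the one that puts the small C1 carbonyl rather than C5 over C14, which sets C8 and C9.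

Step 8
Reactants: 14 (3S,5S,8S,9S,10S,12R)-spiro-lactone bicyclo[2.2.2]oct-13-en-16-one 15,15-dimethyl ketal
Product: 16 (3S,5S,8S,9S,10S,13R)-spiro-lactone bicyclo[3.2.1]octan-16-one 15,15-dimethyl ketal, via C13 boronate 15 (not isolated)
Conditions: RhCl(PPh3)3 (3 mol%), catecholborane, THF, 0 °C to rt; MeOH; then 4-tert-butylcatechol (syringe pump), di-tert-butyl hyponitrite (10 mol%), PhH, 70 °C
Reagents that add atoms: none
Why: RhCl(PPh3)3-catalysed hydroboration with catecholborane is chemoselective for the alkene over the ketones and should place boron on C13, the less hindered alkene carbon (C14 is flanked by quaternary C8), giving 15. An aryloxyl radical from the catechol then releases the C13 radical from boron; this β-keto radical attacks the C16 carbonyl carbon in a 3-exo-trig mode (the only ring closure of the step), the cyclopropanoxyl radical reopens by cleaving C12–C16, and the C12 radical takes a hydrogen atom from the catechol, so C16 has moved from C12 to C13. The closest known reactions are the radical-chain protodeboronation of B-alkylcatecholboranes and the Dowd–Beckwith-type 1,2-acyl migration of β-keto radicals that converts bicyclo[2.2.2]octanones into bicyclo[3.2.1]octanones. The six-membered ring C8–C14–C13–C12–C16–C15 thereby contracts to five-membered ring D while ring C becomes a chair. The new stereocentre C13 is fixed by the cage, since C16 can only bond to the face of C13 on which it already lies, and C12 and C14 become methylene groups. The step needs rearrangement to outrun hydrogen transfer and to run forward: slow addition keeps the donor concentration low, relief of the eclipsing strain of the bicyclo[2.2.2]octane should favour the rearranged radical, and the C1 ketone and the lactone are not β to the radical and stay passive.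

Step 9
Reactants: 16 (3S,5S,8S,9S,10S,13R)-spiro-lactone bicyclo[3.2.1]octan-16-one 15,15-dimethyl ketal
Product: 18 CNP0538153.1, via hydroxy ketal 17 (not isolated)
Conditions: MeMgBr, THF/CH2Cl2, −78 °C; then 2 M HCl, THF, rt
Reagents that add atoms: methylmagnesium bromide, C[Mg]Br; water, O
Why: Grignard addition to the chelation-activated, non-enolisable α,α-dimethoxy ketone C16 should outpace attack on the neopentyl C1 ketone (blocked on both faces) and the lactone, with methyl entering from the exo face of ring D away from the C9–C11–C12 bridge so that the C16 hydroxyl is endo as in the target; acid hydrolysis of the ketal then reveals the C15 ketone.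

**Compound list**

1 | 4,4-dimethylcyclohexa-2,5-dien-1-one | CC1(C)C=CC(=O)C=C1 | starting material
2 | (5R,6S)-6-(1-hydroxyethyl)-4,4-dimethyl-5-[(4,4,5,5-tetramethyl-1,3,2-dioxaborolan-2-yl)methyl]cyclohex-2-en-1-one (carbinol epimers) | CC(O)[C@H]1C(=O)C=CC(C)(C)[C@@H]1CB2OC(C)(C)C(C)(C)O2 | intermediate
3 | methanesulfonate of 2 | CC(OS(C)(=O)=O)[C@H]1C(=O)C=CC(C)(C)[C@@H]1CB2OC(C)(C)C(C)(C)O2 | intermediate
4 | (5S,6E)-6-ethylidene-4,4-dimethyl-5-(Bpin-methyl)cyclohex-2-en-1-one | C/C=C1/C(=O)C=CC(C)(C)[C@@H]1CB2OC(C)(C)C(C)(C)O2 | intermediate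
5 | (5S,6S)-6-ethenyl-6-(hydroxymethyl)-4,4-dimethyl-5-(Bpin-methyl)cyclohex-2-en-1-one | CC1(C)C=CC(=O)[C@@](CO)(C=C)[C@H]1CB2OC(C)(C)C(C)(C)O2 | intermediate
6 | 3-hydroxy-2-methoxybenzoic acid | COc1c(O)cccc1C(=O)O | starting material
7 | tert-butyldimethylsilyl 3-[(tert-butyldimethylsilyl)oxy]-2-methoxybenzoate | COc1c(O[Si](C)(C)C(C)(C)C)cccc1C(=O)O[Si](C)(C)C(C)(C)C | intermediate
8 | 3-[(tert-butyldimethylsilyl)oxy]-2-methoxybenzoyl chloride | COc1c(O[Si](C)(C)C(C)(C)C)cccc1C(Cl)=O | intermediate
9 | [(1S,6S)-1-ethenyl-5,5-dimethyl-2-oxo-6-(Bpin-methyl)cyclohex-3-en-1-yl]methyl 3-[(tert-butyldimethylsilyl)oxy]-2-methoxybenzoate | CC1(C)C=CC(=O)[C@@](COC(=O)c2cccc(O[Si](C)(C)C(C)(C)C)c2OC)(C=C)[C@H]1CB3OC(C)(C)C(C)(C)O3 | intermediate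
10 | borate ester of 9 (C6–O–Bpin in place of C6–Bpin) | CC1(C)C=CC(=O)[C@@](COC(=O)c2cccc(O[Si](C)(C)C(C)(C)C)c2OC)(C=C)[C@H]1COB3OC(C)(C)C(C)(C)O3 | intermediate
11 | [(1S,6S)-1-ethenyl-6-(hydroxymethyl)-5,5-dimethyl-2-oxocyclohex-3-en-1-yl]methyl 3-hydroxy-2-methoxybenzoate | CC1(C)C=CC(=O)[C@@](COC(=O)c2cccc(O)c2OC)(C=C)[C@H]1CO | intermediate
12 | [(1S,2S,5S)-2-ethenyl-8,8-dimethyl-3-oxo-6-oxabicyclo[3.2.1]octan-2-yl]methyl 3-hydroxy-2-methoxybenzoate | CC1(C)[C@@H]2CC(=O)[C@@](COC(=O)c3cccc(O)c3OC)(C=C)[C@H]1CO2 | intermediate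
13 | [(1S,2S,5S)-2-ethenyl-8,8-dimethyl-3-oxo-6-oxabicyclo[3.2.1]octan-2-yl]methyl 6,6-dimethoxy-5-oxocyclohexa-1,3-diene-1-carboxylate | CC1(C)[C@@H]2CC(=O)[C@@](COC(=O)C3=CC=CC(=O)C3(OC)OC)(C=C)[C@H]1CO2 | intermediate
14 | Diels–Alder adduct: (3S,5S,8S,9S,10S,12R) spiro δ-lactone on 15,15-dimethoxy-16-oxobicyclo[2.2.2]oct-13-ene (bridgeheads C8 and C12; ring A as in 12, spiro at C10) | CC1(C)[C@@H]2CC(=O)[C@]3(COC(=O)[C@@]45C=C[C@@H](C[C@H]43)C(=O)C5(OC)OC)[C@H]1CO2 | intermediate
15 | 14 hydroborated across C13=C14, 1,3,2-benzodioxaborol-2-yl on C13 (either C13 epimer; the centre becomes a radical) | CC1(C)[C@@H]2CC(=O)[C@]3(COC(=O)[C@@]45CC(B6Oc7ccccc7O6)[C@@H](C[C@H]43)C(=O)C5(OC)OC)[C@H]1CO2 | intermediate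
16 | (3S,5S,8S,9S,10S,13R) spiro δ-lactone on 15,15-dimethoxy-16-oxobicyclo[3.2.1]octane (target skeleton; bridgeheads C8 and C13) | CC1(C)[C@@H]2CC(=O)[C@]3(COC(=O)[C@@]45C[C@@H](CC[C@H]43)C(=O)C5(OC)OC)[C@H]1CO2 | intermediate
17 | (16R)-16-hydroxy-16-methyl derivative of 16 (15,15-dimethyl ketal of the target) | CC1(C)[C@@H]2CC(=O)[C@]3(COC(=O)[C@@]45C[C@@H](CC[C@H]43)[C@@](C)(O)C5(OC)OC)[C@H]1CO2 | intermediate
18 | CNP0538153.1, (3S,5S,8S,9S,10S,13R,16R) | CC1(C)[C@@H]2CC(=O)[C@]3(COC(=O)[C@@]45C[C@@H](CC[C@H]43)[C@@](C)(O)C5=O)[C@H]1CO2 | target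

**Step count.** Total: 9 steps. Longest linear sequence: 8 steps (steps 1–3 and 5–9, from 1); step 4 is the one-step side branch from 6.

**Steps most likely to fail**

Step 8. The C13 radical may accept a hydrogen atom before it rearranges, or boron may be delivered to C14, so that the unrearranged, simply reduced bicyclo[2.2.2]octanone forms. The fallback sets out from 14: the same Rh-catalysed hydroboration (through boronate 15) is worked up oxidatively (NaBO3·4H2O, THF/H2O) to the C13 secondary alcohol F1. F1 is converted with PhOC(S)Cl, pyridine and DMAP into the O-phenyl thionocarbonate F2. Classical high-dilution reduction (Bu3SnH by syringe pump, AIBN, PhH, 80 °C) generates the same C13 radical at a far lower hydrogen-donor concentration, so the 1,2-acyl shift has time to occur; the sequence comes back to the route at 16.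

Step 1. Transfer of the α-boryl methyl group from zinc to copper may be slow or poorly face-selective, giving low conversion or low enantiomeric purity. The fallback sets out from 1 and comes back at 12:
- Rh-catalysed asymmetric 1,4-addition of potassium vinyltrifluoroborate ([Rh(cod)Cl]2, (S)-BINAP or its antipode, Et3N, toluene/H2O, 80 °C) should give (S)-5-ethenyl-4,4-dimethylcyclohex-2-en-1-one F3.
- Ozonolysis of the isolated vinyl group (O3, pyridine, CH2Cl2, −78 °C) gives aldehyde F4, NaBH(OAc)3 reduces only the aldehyde to alcohol F5, and TBSCl/imidazole gives silyl ether F6.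
- Kinetic enolisation at C10 (LiN(iPr)2, −78 °C) and aldol addition to MeCHO give aldol F7, which is dehydrated through mesylate F8 (MsCl, Et3N; DBU) to ethylidene dienone F9.
- The conditions of steps 3 and 5 then give alcohol F10 and ester F11.
- TBAF removes both silyl groups and closes the ether, giving 12.

Step 7. Dimerisation of the masked o-benzoquinone may outrun the hindered intramolecular cycloaddition. The fallback sets out from 12: NBS (MeCN, 0 °C) should brominate para to the phenolic hydroxyl to give bromophenol F12. Oxidation as in step 7 gives the brominated masked o-benzoquinone F13, whose fully substituted C8=C14 bond blocks dimerisation. Heating gives vinyl bromide adduct F14, and Bu3SnH/AIBN (PhH, 80 °C) removes the bromine, coming back to the route at 14.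

**Further compounds**

F1 | step 8 | C13 alcohol of the bicyclo[2.2.2]octanone (14 hydrated across C13=C14, OH on C13, either epimer) | CC1(C)[C@@H]2CC(=O)[C@]3(COC(=O)[C@@]45CC(O)[C@@H](C[C@H]43)C(=O)C5(OC)OC)[C@H]1CO2
F2 | step 8 | O-phenyl thionocarbonate of F1 | CC1(C)[C@@H]2CC(=O)[C@]3(COC(=O)[C@@]45CC(OC(=S)Oc6ccccc6)[C@@H](C[C@H]43)C(=O)C5(OC)OC)[C@H]1CO2
F3 | step 1 | (S)-5-ethenyl-4,4-dimethylcyclohex-2-en-1-one | CC1(C)C=CC(=O)C[C@H]1C=C
F4 | step 1 | (1R)-2,2-dimethyl-5-oxocyclohex-3-ene-1-carbaldehyde | CC1(C)C=CC(=O)C[C@H]1C=O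
F5 | step 1 | (5R)-5-(hydroxymethyl)-4,4-dimethylcyclohex-2-en-1-one | CC1(C)C=CC(=O)C[C@H]1CO
F6 | step 1 | (5R)-5-{[(tert-butyldimethylsilyl)oxy]methyl}-4,4-dimethylcyclohex-2-en-1-one | CC1(C)C=CC(=O)C[C@H]1CO[Si](C)(C)C(C)(C)C
F7 | step 1 | (5R,6S)-5-{[(tert-butyldimethylsilyl)oxy]methyl}-6-(1-hydroxyethyl)-4,4-dimethylcyclohex-2-en-1-one (carbinol epimers) | CC(O)[C@H]1C(=O)C=CC(C)(C)[C@@H]1CO[Si](C)(C)C(C)(C)C
F8 | step 1 | methanesulfonate of F7 | CC(OS(C)(=O)=O)[C@H]1C(=O)C=CC(C)(C)[C@@H]1CO[Si](C)(C)C(C)(C)C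
F9 | step 1 | (5S,6E)-5-{[(tert-butyldimethylsilyl)oxy]methyl}-6-ethylidene-4,4-dimethylcyclohex-2-en-1-one | C/C=C1/C(=O)C=CC(C)(C)[C@@H]1CO[Si](C)(C)C(C)(C)C
F10 | step 1 | (5S,6S)-5-{[(tert-butyldimethylsilyl)oxy]methyl}-6-ethenyl-6-(hydroxymethyl)-4,4-dimethylcyclohex-2-en-1-one | CC1(C)C=CC(=O)[C@@](CO)(C=C)[C@H]1CO[Si](C)(C)C(C)(C)C
F11 | step 1 | [(1S,6S)-6-{[(tert-butyldimethylsilyl)oxy]methyl}-1-ethenyl-5,5-dimethyl-2-oxocyclohex-3-en-1-yl]methyl 3-[(tert-butyldimethylsilyl)oxy]-2-methoxybenzoate | CC1(C)C=CC(=O)[C@@](COC(=O)c2cccc(O[Si](C)(C)C(C)(C)C)c2OC)(C=C)[C@H]1CO[Si](C)(C)C(C)(C)C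
F12 | step 7 | [(1S,2S,5S)-2-ethenyl-8,8-dimethyl-3-oxo-6-oxabicyclo[3.2.1]octan-2-yl]methyl 6-bromo-3-hydroxy-2-methoxybenzoate | CC1(C)[C@@H]2CC(=O)[C@@](COC(=O)c3c(Br)ccc(O)c3OC)(C=C)[C@H]1CO2
F13 | step 7 | [(1S,2S,5S)-2-ethenyl-8,8-dimethyl-3-oxo-6-oxabicyclo[3.2.1]octan-2-yl]methyl 2-bromo-6,6-dimethoxy-5-oxocyclohexa-1,3-diene-1-carboxylate | CC1(C)[C@@H]2CC(=O)[C@@](COC(=O)C3=C(Br)C=CC(=O)C3(OC)OC)(C=C)[C@H]1CO2
F14 | step 7 | 14-bromo derivative of Diels–Alder adduct 14 (vinyl bromide at C14) | CC1(C)[C@@H]2CC(=O)[C@]3(COC(=O)[C@@]45C(Br)=C[C@@H](C[C@H]43)C(=O)C5(OC)OC)[C@H]1CO2
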